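# Proposed synthesis of CNP0189756.1 (compound 36)

## Analysis of the target

Target 36 is a monocyclic 1,2-dioxane (ring O1–O2–C3–C4–C5–C6) on a chain numbered from the ester carbon C1 to the benzylic carbon C12; C3 carries the C2–C1 methyl acetate arm, C4 a methyl group, and C6 a methyl group plus the C7–C12 side chain. The stereocentres are C3 (S), C4 (R) and the fully substituted C6 (R); the acetate arm is trans to the C4 methyl group and the C4 methyl group is cis to C7, so one chair has these three groups equatorial and only the C6 methyl group axial. The side chain is a (2E,4E)-2-methylhexa-2,4-dienyl unit (C8=C9, C10=C11) whose trisubstituted C8=C9 bond needs defined geometry and whose C12 methylene is both allylic and benzylic. Sensitive sites are the O–O bond (hydrides, organolithium and organocopper reagents, low-valent metals, radicals), C3–H (base-induced Kornblum–DeLaMare cleavage), the C2 methylene (an ester enolate expels O2 from C3) and the skipped phenyl/diene unit (isomerisation toward styrene conjugation). The synthesis is hard because C6 is a tertiary peroxy carbon that cannot be made by SN2 attack of a peroxide nucleophile, must be set 1,3 to C4, and, once the peroxide exists, leaves only mild, non-reducing chemistry for the diene. The strategy rests on C3, which is bonded to ring oxygen O2 and, through C2, to the carboxyl carbon C1. That is the pattern left when an oxygen nucleophile and CO add across a terminal C2=C3 double bond, so O2–C3 and C1–C2 can both come from one oxypalladation–carbonylation of a C4 vinyl group by a C6 hydroperoxide.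

## Retrosynthetic reasoning

**C8–CH3 (36 ⇒ 35 ⇒ 33 ⇒ 32 ⇒ 31).** The methyl group on C8 is cut first, giving dienyl triflate 35 and, behind it, the β,γ-unsaturated ketone 33. The C8=C9 geometry then follows from the geometry of an extended enolate and not from an olefination of a ketone, which would give isomer mixtures. The only organometallic used near the peroxide is a mild organozinc nucleophile. Ketone 33 comes from carbinol 32 and its silyl ether 31; the C8 oxygen is needed earlier in any case.

**O2–C3 and C1–C2 (31 ⇒ 28 + 29 + 30).** Both bonds at C2–C3 are cut together. The precursor is tertiary hydroperoxide 28 with a C4 vinyl group, plus carbon monoxide 29 and methanol 30. The forward reaction has to close the ring at C3 on the face that puts the new arm trans to the C4 methyl group and to trap the alkylpalladium with CO. This is preferred to an oxa-Michael closure because a vinyl group, unlike an enoate, passes unchanged through the organometallic steps that build the chain.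

**C6–OO (28 ⇒ 26 ⇒ 25).** The tertiary C–O bond of the hydroperoxide is traced to oxetane 25, opened at C6 with inversion. No other substitution at a tertiary carbon offers stereochemical fidelity. The opening also frees the C8 hydroxyl that later becomes the ketone. Hydroxy hydroperoxide 26 is silylated at C8 to give 28.

**C8–O of the oxetane (25 ⇒ 23).** The ring is cut at the secondary carbon, giving 1,3-diol 23. Closure inverts C8, which is of no consequence, and retains C6. The diol must therefore carry C6 in the (S) configuration, opposite in sense to the target.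

**C5–C6 (23 ⇒ 22 ⇒ 19 + 6).** This cut divides the chain into two fragments of similar size. The forward step is the addition of the organometallic from iodide 6 to β-alkoxy methyl ketone 19. The C8 ether oxygen serves as a chelating relay for C6 and is the same oxygen that later closes the oxetane. The C4 centre comes unchanged from ester 1 through 6.

**C9–C10 and C6–C7 (19 ⇒ 18 ⇒ 17 ⇒ 14 + 9; 14 ⇒ 10 + 11).** The homoallylic carbinol is cut next to the alkene, giving terminal epoxide 14 and alkenyl iodide 9. This avoids a labile β,γ-unsaturated aldehyde and fixes the C10=C11 geometry. Epoxide 14 comes from dithiane 10, a masked C6 ketone, and epichlorohydrin 11, which supplies C7–C9 and the C8 configuration.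

**Fragments (9 ⇒ 7; 6 ⇒ 5 ⇒ 4 ⇒ 3 ⇒ 2 ⇒ 1).** Iodide 9 is the hydrozirconation–iodination product of alkyne 7. Iodide 6 is reached from ester 1: the ester carbon becomes the vinyl group and the hydroxymethyl carbon becomes C5.

## Alternatives that were turned down

**Alternative 1:** Both ring C–O bonds are cut, back to cyclobutene A2, whose alkene carbons are C3 and C6. Forward, ozonolysis in an alcohol solvent cleaves the strained alkene; the solvent traps the carbonyl oxide, and the resulting hydroperoxide adds to the ketone four carbons away, closing bis(peroxyketal) A1.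
- For: one operation builds the ring with the ester arm and a vinyl bromide handle in place, and no transition metal meets a hydroperoxide. On ring-forming step economy and precedent it is stronger than the chosen route.
- Against: in A1, C3 and C6 are both at the ketal level. C3 still needs hydrogen and C6 still needs its methyl group. Each must be delivered to a peroxycarbenium ion with facial control, and a methyl carbanion equivalent that spares a peroxide is lacking. A1 forms as ketal epimers and regioisomers, and the enantioenriched tetrasubstituted cyclobutene A2 is itself a demanding intermediate.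
- Comparison: the chosen route fixes C4 and C6 before the ring exists and sets C3 through a chair. It accepts an unprecedented palladium step in exchange for firm control of all three centres.

**Alternative 2:** The O–O bond is cut last, back to bis(aminooxy) ester A4. Forward, a hypervalent iodine oxidant couples the two nitrogens, the nitrogen atoms depart together as gas, and the two oxygens join to give dioxane A3.
- For: C3 and C6 are fixed beforehand as ordinary C–O bonds and are retained, and the peroxide appears only at the end. On stereochemical certainty at C3, and on not carrying a hydroperoxide through several steps, it is stronger than the chosen route.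
- Against: fragmentation of the O–N=N–O unit releases two alkoxyl radicals. O–O formation then depends on cage recombination, in competition with β-scission at the tertiary C6 alkoxyl (which can expel an allyl-stabilised side chain) and with 1,5-hydrogen transfer. O-amination of the tertiary C6 alcohol is difficult in itself. A3 still lacks C9–C12, so deprotection, oxidation and a geometry-defining olefination follow on the peroxide.
- Comparison: the chosen key step is also new, but each of its elementary steps has polar precedent, it passes through no free alkoxyl radical, and it delivers C1 and the full side-chain skeleton at the ring-forming stage.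

**Alternative 3:** The C6–O bond is cut, back to A6, a secondary C3 hydroperoxide tethered to a 2,2,4-trisubstituted oxetane. Forward, silyl triflate activation lets the hydroperoxide attack C6 from the rear (6-exo, inversion), giving dioxane A5 with a free C8 hydroxyl.
- For: intramolecular opening of an oxetane by a hydroperoxide is a known route to 1,2-dioxanes, it is stereospecific at C6, and the freed hydroxyl feeds the same ketone/triflate endgame. On precedent for the ring closure it is stronger than the chosen route.
- Against: A6 needs a configurationally defined secondary hydroperoxide at C3, next to the C4 branch. Displacement there is slow and elimination-prone, and the product has an α-hydrogen and is base-labile. C3, C4 and C6 must all be set in the open chain. C1 arrives as a silyl ether, so desilylation, two oxidations and esterification follow next to the peroxide.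
- Comparison: the chosen route uses the same oxetane logic intermolecularly, handles only a robust tertiary hydroperoxide, creates C3 during ring closure, and reaches the ester oxidation level directly, saving about four steps.

Key step: step 16

Remark on the chemistry: locants C1–C12 follow the ester chain of 36 throughout. Compounds 1, 7, 10, 11, 29 and 30 are taken as commercial. C8 is carried as a single epimer set by 11; it only directs step 11 and is destroyed in step 18.

## Route

Step 1
Reactants: 1 methyl (2R)-3-hydroxy-2-methylpropanoate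
Product: 2 methyl (2R)-3-{[tert-butyl(dimethyl)silyl]oxy}-2-methylpropanoate
Conditions: TBSCl, imidazole, CH2Cl2, 0 °C → rt
Reagents that add atoms: tert-butyl(chloro)dimethylsilane, CC(C)(C)[Si](C)(C)Cl
Why: Routine silylation of a primary alcohol; the stereocentre is not involved.

Step 2
Reactants: 2 methyl (2R)-3-{[tert-butyl(dimethyl)silyl]oxy}-2-methylpropanoate
Product: 3 (2R)-3-{[tert-butyl(dimethyl)silyl]oxy}-2-methylpropanal
Conditions: i-Bu2AlH (1.05 equiv), CH2Cl2, –78 °C; MeOH, aq. potassium sodium tartrate
Reagents that add atoms: none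
Why: Partial ester reduction: at –78 °C the aluminium hemiacetal persists and releases the aldehyde only on work-up. The α-stereocentre should survive if the aldehyde is used at once without chromatography.

Step 3
Reactants: 3 (2R)-3-{[tert-butyl(dimethyl)silyl]oxy}-2-methylpropanal
Product: 4 tert-butyl(dimethyl){[(2S)-2-methylbut-3-enyl]oxy}silane
Conditions: Ph3PCH3Br, n-BuLi, THF, –78 → 0 °C
Reagents that add atoms: methyltriphenylphosphonium bromide, C[P+](c1ccccc1)(c1ccccc1)c1ccccc1.[Br-]
Why: Wittig methylenation with the non-stabilised ylide is fast at low temperature, so the aldehyde is consumed before it can enolise. The descriptor changes only because the priorities change.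

Step 4
Reactants: 4 tert-butyl(dimethyl){[(2S)-2-methylbut-3-enyl]oxy}silane
Product: 5 (2S)-2-methylbut-3-en-1-ol
Conditions: Bu4NF, THF, 0 °C → rt; careful distillation
Reagents that add atoms: none
Why: Fluoride cleaves the primary silyl ether. The volatile alcohol is isolated by distillation and not by evaporation.

Step 5
Reactants: 5 (2S)-2-methylbut-3-en-1-ol
Product: 6 (3S)-4-iodo-3-methylbut-1-ene
Conditions: I2, PPh3, imidazole, Et2O–MeCN, 0 °C → rt
Reagents that add atoms: iodine, II
Why: Appel-type iodination by SN2 at the primary carbon; the neighbouring stereocentre is untouched.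

Step 6
Reactants: 7 prop-2-ynylbenzene
Product: 9 [(E)-3-iodoprop-2-enyl]benzene, via chlorobis(cyclopentadienyl)[(E)-3-phenylprop-1-enyl]zirconium 8 (not isolated)
Conditions: Cp2Zr(H)Cl, CH2Cl2, rt; I2, 0 °C
Reagents that add atoms: iodine, II
Why: Syn hydrozirconation places zirconium on the terminal carbon, and iodinolysis of the C–Zr bond goes with retention, so the (E)-iodide results.

Step 7
Reactants: 10 2-methyl-1,3-dithiane; 11 (2R)-2-(chloromethyl)oxirane
Product: 14 2-methyl-2-{[(2R)-oxiran-2-yl]methyl}-1,3-dithiane, via 2-lithio-2-methyl-1,3-dithiane 12 (not isolated), via lithium (2R)-1-chloro-3-(2-methyl-1,3-dithian-2-yl)propan-2-olate 13 (not isolated)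
Conditions: n-BuLi, THF, –25 °C; 11, –78 °C → rt
Reagents that add atoms: none
Why: Corey–Seebach umpolung: the lithiated dithiane opens the epoxide at its CH2 terminus, and the chlorohydrin alkoxide closes to the new terminal epoxide on warming. The C–O bond at the stereocentre is never broken, so its configuration is retained.

Step 8
Reactants: 9 [(E)-3-iodoprop-2-enyl]benzene; 14 2-methyl-2-{[(2R)-oxiran-2-yl]methyl}-1,3-dithiane
Product: 17 (2S,4E)-1-(2-methyl-1,3-dithian-2-yl)-6-phenylhex-4-en-2-ol, via [(E)-3-phenylprop-1-enyl]lithium 15 (not isolated), via bromo[(E)-3-phenylprop-1-enyl]magnesium 16 (not isolated)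
Conditions: 9, t-BuLi (2 equiv), Et2O, –78 °C; MgBr2·OEt2; 14, CuI (10 mol %), THF, –40 → 0 °C
Reagents that add atoms: none
Why: Iodine–lithium exchange keeps the alkene geometry, and the copper-catalysed Grignard reagent opens the terminal epoxide by SN2 at its CH2 carbon (C9). The carbinol carbon is not touched; its descriptor changes from R to S by priority only.

Step 9
Reactants: 17 (2S,4E)-1-(2-methyl-1,3-dithian-2-yl)-6-phenylhex-4-en-2-ol
Product: 18 2-[(2S,4E)-2-[(4-methoxyphenyl)methoxy]-6-phenylhex-4-enyl]-2-methyl-1,3-dithiane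
Conditions: NaH, 4-MeOC6H4CH2Cl, Bu4NI (cat.), THF–DMF, 0 °C → rt
Reagents that add atoms: 4-methoxybenzyl chloride, COc1ccc(CCl)cc1
Why: Williamson etherification. The 4-methoxybenzyl ether is chosen because its oxygen can chelate magnesium in step 11 and it is removed oxidatively in step 12.

Step 10
Reactants: 18 2-[(2S,4E)-2-[(4-methoxyphenyl)methoxy]-6-phenylhex-4-enyl]-2-methyl-1,3-dithiane
Product: 19 (4S,6E)-4-[(4-methoxyphenyl)methoxy]-8-phenyloct-6-en-2-one
Conditions: MeI, CaCO3, MeCN–H2O (9:1), 40 °C
Reagents that add atoms: water, O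
Why: S-Methylation turns the dithiane into a leaving group and water hydrolyses the thionium ion (dithiane unmasking). The buffered, non-oxidising conditions should spare the alkene, the benzyl ether and the β-alkoxy ketone.

Step 11
Reactants: 6 (3S)-4-iodo-3-methylbut-1-ene; 19 (4S,6E)-4-[(4-methoxyphenyl)methoxy]-8-phenyloct-6-en-2-one
Product: 22 (3R,5S,7S,9E)-7-[(4-methoxyphenyl)methoxy]-3,5-dimethyl-11-phenylundeca-1,9-dien-5-ol, via [(2R)-2-methylbut-3-enyl]lithium 20 (not isolated), via bromo[(2S)-2-methylbut-3-enyl]magnesium 21 (not isolated)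
Conditions: 6, t-BuLi (2.1 equiv), Et2O–pentane, –78 °C; MgBr2·OEt2; added to 19, MgBr2·OEt2, CH2Cl2, –78 → –40 °C
Reagents that add atoms: none
Why: Chelation-controlled Grignard addition (Cram chelate, 1,3-induction): magnesium bridges the ketone and ether oxygens in a half-chair with the C9 chain equatorial, and the nucleophile enters axially, trans to that chain, which should set the tertiary carbinol as (S). The organometallic is made and used at –78 °C, so the homoallyl/cyclopropylcarbinyl rearrangement cannot scramble C4.

Step 12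
Reactants: 22 (3R,5S,7S,9E)-7-[(4-methoxyphenyl)methoxy]-3,5-dimethyl-11-phenylundeca-1,9-dien-5-ol
Product: 23 (3R,5S,7S,9E)-3,5-dimethyl-11-phenylundeca-1,9-diene-5,7-diol
Conditions: DDQ, CH2Cl2–pH 7 buffer, 0 °C
Reagents that add atoms: none
Why: Oxidative cleavage of the electron-rich benzyl ether through its oxocarbenium ion; the alkenes and the tertiary alcohol are inert. Any minor C6 epimer from step 11 is removed here by chromatography.

Step 13
Reactants: 23 (3R,5S,7S,9E)-3,5-dimethyl-11-phenylundeca-1,9-diene-5,7-diol
Product: 25 (2S,4R)-2-methyl-2-[(2R)-2-methylbut-3-enyl]-4-[(E)-4-phenylbut-2-enyl]oxetane, via (3R,5S,7S,9E)-5-hydroxy-3,5-dimethyl-11-phenylundeca-1,9-dien-7-yl 4-methylbenzenesulfonate 24 (not isolated)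
Conditions: n-BuLi (1.0 equiv), THF, –78 → 0 °C; TsCl; n-BuLi (1.05 equiv), 0 → 45 °C
Reagents that add atoms: none
Why: Only the secondary alkoxide is sulfonylated, and the tertiary alkoxide then closes the ring by intramolecular Williamson etherification (4-exo-tet), helped by the Thorpe–Ingold effect of the quaternary carbon. The secondary carbon is inverted and the tertiary one retained; a lithium alkoxide as the only base keeps E2 loss of the sulfonate toward the allylic position low.

Step 14
Reactants: 25 (2S,4R)-2-methyl-2-[(2R)-2-methylbut-3-enyl]-4-[(E)-4-phenylbut-2-enyl]oxetane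
Product: 26 (2E,5R,7R,9R)-7-hydroperoxy-7,9-dimethyl-1-phenylundeca-2,10-dien-5-ol
Conditions: anhydrous H2O2 in Et2O (10 equiv), TMSOTf (0.2 equiv), –78 → –30 °C; aq. NaHCO3
Reagents that add atoms: hydrogen peroxide, OO
Why: Lewis-acid-promoted perhydrolysis of an oxetane, a known opening mode for 2,2-disubstituted and 2,2,4-trisubstituted oxetanes: the silylated ring oxygen is displaced at the tertiary carbon, which best carries positive charge, by H2O2 from the rear of a tight ion pair. The tertiary centre is inverted to (R) and the secondary oxygen is released as the alcohol; the large excess of H2O2 should outrun participation by the remote alkene.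

Step 15
Reactants: 26 (2E,5R,7R,9R)-7-hydroperoxy-7,9-dimethyl-1-phenylundeca-2,10-dien-5-ol
Product: 28 tert-butyl{[(2E,5R,7R,9R)-7-hydroperoxy-7,9-dimethyl-1-phenylundeca-2,10-dien-5-yl]oxy}dimethylsilane, via tert-butyl{[(2E,5R,7R,9R)-7-{[tert-butyl(dimethyl)silyl]peroxy}-7,9-dimethyl-1-phenylundeca-2,10-dien-5-yl]oxy}dimethylsilane 27 (not isolated)
Conditions: TBSOTf (2.5 equiv), 2,6-lutidine, CH2Cl2, –78 → 0 °C; then MeOH, K2CO3 (cat.), 0 °C
Reagents that add atoms: tert-butyldimethylsilyl trifluoromethanesulfonate, CC(C)(C)[Si](C)(C)OS(=O)(=O)C(F)(F)F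
Why: Both the hydroxyl and the hydroperoxide are silylated. The silyl peroxide is then methanolysed selectively, because a peroxide anion leaves silicon far more readily than a secondary alkoxide. The tertiary hydroperoxide has no α-hydrogen and tolerates the mild base.

Step 16
Reactants: 28 tert-butyl{[(2E,5R,7R,9R)-7-hydroperoxy-7,9-dimethyl-1-phenylundeca-2,10-dien-5-yl]oxy}dimethylsilane; 29 carbon monoxide; 30 methanol
Product: 31 methyl 2-[(3S,4R,6R)-6-[(2R,4E)-2-{[tert-butyl(dimethyl)silyl]oxy}-6-phenylhex-4-enyl]-4,6-dimethyl-1,2-dioxan-3-yl]acetate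
Conditions: PdCl2(MeCN)2 (10 mol %), 1,4-benzoquinone (1.5 equiv), CO (1 atm), MeOH–CH2Cl2, 0 °C → rt
Reagents that add atoms: none
Why: Proposed new method: divalent palladium binds the monosubstituted C2=C3 alkene, the terminal hydroperoxide oxygen attacks C3, and the resulting primary alkylpalladium at C2 inserts CO; methanolysis of the acylpalladium gives the methyl ester and zerovalent palladium, which 1,4-benzoquinone reoxidises while taking up the HCl released, so the medium stays near neutral. The closest known reaction types are the palladium-catalysed alkoxycarbonylative cyclisation of hydroxy alkenes to tetrahydropyranylacetates and the divalent-palladium-catalysed cyclisation of unsaturated hydroperoxides to 1,2-dioxanes; their merger on a hydroperoxide is not known. The 1,2-dioxane closes in the 6-exo-trig mode through a chair in which the C4 methyl group, the C7 chain and the coordinated alkene are equatorial and only the C6 methyl group is axial, the flipped chair being ruled out by a syn-diaxial contact between the C4 methyl group and C7. The one new stereocentre, C3, is therefore controlled by the existing C4 and C6 centres and should come out (S), with the acetate arm trans to the C4 methyl group. The step needs three selectivities: reaction at the terminal alkene, which binds palladium better than the 1,2-disubstituted C10=C11 alkene; attack by the tethered hydroperoxide and not by solvent methanol, secured by intramolecularity and the high nucleophilicity of a peroxide oxygen; and CO insertion ahead of β-hydride elimination, secured by the CO atmosphere. The tertiary hydroperoxide has no α-hydrogen and so cannot fragment to a ketone under these conditions.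

Step 17
Reactants: 31 methyl 2-[(3S,4R,6R)-6-[(2R,4E)-2-{[tert-butyl(dimethyl)silyl]oxy}-6-phenylhex-4-enyl]-4,6-dimethyl-1,2-dioxan-3-yl]acetate
Product: 32 methyl 2-[(3S,4R,6R)-6-[(2R,4E)-2-hydroxy-6-phenylhex-4-enyl]-4,6-dimethyl-1,2-dioxan-3-yl]acetate
Conditions: HF·pyridine, pyridine, THF, 0 °C → rt
Reagents that add atoms: none
Why: Acidic fluoride removes the silyl ether without base, so the β-peroxy ester cannot open by E1cB. Any 32 already formed by silyl loss in step 16 joins the route here.

Step 18
Reactants: 32 methyl 2-[(3S,4R,6R)-6-[(2R,4E)-2-hydroxy-6-phenylhex-4-enyl]-4,6-dimethyl-1,2-dioxan-3-yl]acetate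
Product: 33 methyl 2-[(3S,4R,6R)-4,6-dimethyl-6-[(E)-2-oxo-6-phenylhex-4-enyl]-1,2-dioxan-3-yl]acetate
Conditions: Dess–Martin periodinane, pyridine, CH2Cl2, 0 °C
Reagents that add atoms: none
Why: Dess–Martin oxidation under pyridine buffer should give the β,γ-unsaturated ketone without moving the C10=C11 bond; the peroxide and the ester are inert to the reagent.

Step 19
Reactants: 33 methyl 2-[(3S,4R,6R)-4,6-dimethyl-6-[(E)-2-oxo-6-phenylhex-4-enyl]-1,2-dioxan-3-yl]acetate
Product: 35 methyl 2-[(3S,4R,6R)-4,6-dimethyl-6-[(2Z,4E)-6-phenyl-2-{[(trifluoromethyl)sulfonyl]oxy}hexa-2,4-dienyl]-1,2-dioxan-3-yl]acetate, via potassium (2Z,4E)-1-[(3R,5R,6S)-6-(2-methoxy-2-oxoethyl)-3,5-dimethyl-1,2-dioxan-3-yl]-6-phenylhexa-2,4-dien-2-olate 34 (not isolated)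
Conditions: KN(SiMe3)2 (1.05 equiv), THF, –78 °C; Comins' reagent, –78 °C
Reagents that add atoms: N-(5-chloropyridin-2-yl)-1,1,1-trifluoro-N-[(trifluoromethyl)sulfonyl]methanesulfonamide, O=S(=O)(N(c1ccc(Cl)cn1)S(=O)(=O)C(F)(F)F)C(F)(F)F
Why: Kinetic enolisation at C9, which is both α to the ketone and allylic and hence the most acidic and most accessible site, gives the extended enolate with oxygen cis to C10 (this avoids allylic 1,3-strain with the C7 methylene). O-Sulfonylation (enol triflate formation) fixes that geometry as the (2Z)-triflate. Deprotonation at C7, C3 or C2, each of which would open the peroxide, should be slower at –78 °C with one equivalent of a hindered base.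

Step 20
Reactants: 35 methyl 2-[(3S,4R,6R)-4,6-dimethyl-6-[(2Z,4E)-6-phenyl-2-{[(trifluoromethyl)sulfonyl]oxy}hexa-2,4-dienyl]-1,2-dioxan-3-yl]acetate
Product: 36 methyl 2-[(3S,4R,6R)-4,6-dimethyl-6-[(2E,4E)-2-methyl-6-phenylhexa-2,4-dienyl]-1,2-dioxan-3-yl]acetate
Conditions: MeZnCl, Pd(PPh3)4 (5 mol %), THF, 0 °C → rt
Reagents that add atoms: methylzinc chloride, C[Zn]Cl
Why: Negishi coupling: oxidative addition into the C–OTf bond, transmetalation from zinc and reductive elimination all proceed with retention, so the (2Z)-triflate becomes the (2E)-methyl diene. Methylzinc chloride should attack neither the ester nor the dialkyl peroxide, and an unstrained monocyclic 1,2-dioxane is expected to tolerate the catalyst at room temperature.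

## Compound list

1 | methyl (2R)-3-hydroxy-2-methylpropanoate | COC(=O)[C@H](C)CO | starting material
2 | methyl (2R)-3-{[tert-butyl(dimethyl)silyl]oxy}-2-methylpropanoate | COC(=O)[C@H](C)CO[Si](C)(C)C(C)(C)C | intermediate
3 | (2R)-3-{[tert-butyl(dimethyl)silyl]oxy}-2-methylpropanal | O=C[C@H](C)CO[Si](C)(C)C(C)(C)C | intermediate
4 | tert-butyl(dimethyl){[(2S)-2-methylbut-3-enyl]oxy}silane | C=C[C@H](C)CO[Si](C)(C)C(C)(C)C | intermediate
5 | (2S)-2-methylbut-3-en-1-ol | C=C[C@H](C)CO | intermediate
6 | (3S)-4-iodo-3-methylbut-1-ene | C=C[C@H](C)CI | intermediate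
7 | prop-2-ynylbenzene | C#CCc1ccccc1 | starting material
8 | chlorobis(cyclopentadienyl)[(E)-3-phenylprop-1-enyl]zirconium | Cl[Zr](/C=C/Cc1ccccc1)(C1C=CC=C1)C1C=CC=C1 | intermediate
9 | [(E)-3-iodoprop-2-enyl]benzene | I/C=C/Cc1ccccc1 | intermediate
10 | 2-methyl-1,3-dithiane | CC1SCCCS1 | starting material
11 | (2R)-2-(chloromethyl)oxirane | ClC[C@H]1CO1 | starting material
12 | 2-lithio-2-methyl-1,3-dithiane | [Li]C1(C)SCCCS1 | intermediate
13 | lithium (2R)-1-chloro-3-(2-methyl-1,3-dithian-2-yl)propan-2-olate | ClC[C@H]([O-])CC1(C)SCCCS1.[Li+] | intermediate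
14 | 2-methyl-2-{[(2R)-oxiran-2-yl]methyl}-1,3-dithiane | CC1(C[C@@H]2CO2)SCCCS1 | intermediate
15 | [(E)-3-phenylprop-1-enyl]lithium | [Li]/C=C/Cc1ccccc1 | intermediate
16 | bromo[(E)-3-phenylprop-1-enyl]magnesium | Br[Mg]/C=C/Cc1ccccc1 | intermediate
17 | (2S,4E)-1-(2-methyl-1,3-dithian-2-yl)-6-phenylhex-4-en-2-ol | CC1(C[C@@H](O)C/C=C/Cc2ccccc2)SCCCS1 | intermediate
18 | 2-[(2S,4E)-2-[(4-methoxyphenyl)methoxy]-6-phenylhex-4-enyl]-2-methyl-1,3-dithiane | CC1(C[C@@H](OCc2ccc(OC)cc2)C/C=C/Cc2ccccc2)SCCCS1 | intermediate
19 | (4S,6E)-4-[(4-methoxyphenyl)methoxy]-8-phenyloct-6-en-2-one | CC(=O)C[C@@H](OCc1ccc(OC)cc1)C/C=C/Cc1ccccc1 | intermediate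
20 | [(2R)-2-methylbut-3-enyl]lithium | [Li]C[C@@H](C)C=C | intermediate
21 | bromo[(2S)-2-methylbut-3-enyl]magnesium | Br[Mg]C[C@@H](C)C=C | intermediate
22 | (3R,5S,7S,9E)-7-[(4-methoxyphenyl)methoxy]-3,5-dimethyl-11-phenylundeca-1,9-dien-5-ol | C=C[C@H](C)C[C@](C)(O)C[C@@H](OCc1ccc(OC)cc1)C/C=C/Cc1ccccc1 | intermediate
23 | (3R,5S,7S,9E)-3,5-dimethyl-11-phenylundeca-1,9-diene-5,7-diol | C=C[C@H](C)C[C@](C)(O)C[C@@H](O)C/C=C/Cc1ccccc1 | intermediate
24 | (3R,5S,7S,9E)-5-hydroxy-3,5-dimethyl-11-phenylundeca-1,9-dien-7-yl 4-methylbenzenesulfonate | C=C[C@H](C)C[C@](C)(O)C[C@@H](OS(=O)(=O)c1ccc(C)cc1)C/C=C/Cc1ccccc1 | intermediate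
25 | (2S,4R)-2-methyl-2-[(2R)-2-methylbut-3-enyl]-4-[(E)-4-phenylbut-2-enyl]oxetane | C=C[C@H](C)C[C@@]1(C)C[C@@H](C/C=C/Cc2ccccc2)O1 | intermediate
26 | (2E,5R,7R,9R)-7-hydroperoxy-7,9-dimethyl-1-phenylundeca-2,10-dien-5-ol | C=C[C@H](C)C[C@@](C)(OO)C[C@H](O)C/C=C/Cc1ccccc1 | intermediate
27 | tert-butyl{[(2E,5R,7R,9R)-7-{[tert-butyl(dimethyl)silyl]peroxy}-7,9-dimethyl-1-phenylundeca-2,10-dien-5-yl]oxy}dimethylsilane | C=C[C@H](C)C[C@@](C)(OO[Si](C)(C)C(C)(C)C)C[C@H](O[Si](C)(C)C(C)(C)C)C/C=C/Cc1ccccc1 | intermediate
28 | tert-butyl{[(2E,5R,7R,9R)-7-hydroperoxy-7,9-dimethyl-1-phenylundeca-2,10-dien-5-yl]oxy}dimethylsilane | C=C[C@H](C)C[C@@](C)(OO)C[C@H](O[Si](C)(C)C(C)(C)C)C/C=C/Cc1ccccc1 | intermediate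
29 | carbon monoxide | [C-]#[O+] | starting material
30 | methanol | CO | starting material
31 | methyl 2-[(3S,4R,6R)-6-[(2R,4E)-2-{[tert-butyl(dimethyl)silyl]oxy}-6-phenylhex-4-enyl]-4,6-dimethyl-1,2-dioxan-3-yl]acetate | COC(=O)C[C@@H]1OO[C@@](C)(C[C@H](O[Si](C)(C)C(C)(C)C)C/C=C/Cc2ccccc2)C[C@H]1C | intermediate
32 | methyl 2-[(3S,4R,6R)-6-[(2R,4E)-2-hydroxy-6-phenylhex-4-enyl]-4,6-dimethyl-1,2-dioxan-3-yl]acetate | COC(=O)C[C@@H]1OO[C@@](C)(C[C@H](O)C/C=C/Cc2ccccc2)C[C@H]1C | intermediate
33 | methyl 2-[(3S,4R,6R)-4,6-dimethyl-6-[(E)-2-oxo-6-phenylhex-4-enyl]-1,2-dioxan-3-yl]acetate | COC(=O)C[C@@H]1OO[C@@](C)(CC(=O)C/C=C/Cc2ccccc2)C[C@H]1C | intermediate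
34 | potassium (2Z,4E)-1-[(3R,5R,6S)-6-(2-methoxy-2-oxoethyl)-3,5-dimethyl-1,2-dioxan-3-yl]-6-phenylhexa-2,4-dien-2-olate | COC(=O)C[C@@H]1OO[C@@](C)(C/C([O-])=C/C=C/Cc2ccccc2)C[C@H]1C.[K+] | intermediate
35 | methyl 2-[(3S,4R,6R)-4,6-dimethyl-6-[(2Z,4E)-6-phenyl-2-{[(trifluoromethyl)sulfonyl]oxy}hexa-2,4-dienyl]-1,2-dioxan-3-yl]acetate | COC(=O)C[C@@H]1OO[C@@](C)(C/C(OS(=O)(=O)C(F)(F)F)=C/C=C/Cc2ccccc2)C[C@H]1C | intermediate
36 | methyl 2-[(3S,4R,6R)-4,6-dimethyl-6-[(2E,4E)-2-methyl-6-phenylhexa-2,4-dienyl]-1,2-dioxan-3-yl]acetate | COC(=O)C[C@@H]1OO[C@@](C)(C/C(C)=C/C=C/Cc2ccccc2)C[C@H]1C | target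

## Step count and risk

Total step count: 20.
Longest linear sequence: 15 steps (steps 1–5, then 11–20).

**Step 16 (key step).**
- What may go wrong: the primary alkylpalladium carries a peroxide oxygen on the neighbouring carbon. It may collapse by O–O heterolysis with hydride shift, a Wacker-type oxidation of the vinyl group by its own hydroperoxide that leaves a methyl ketone and the C6 alcohol. Alternatively the hydroperoxide may be consumed in redox cycling with zerovalent palladium. Either would happen before CO insertion. Ring closure through a boat, eroding C3 selectivity, is the lesser concern.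
- Fallback with known reaction types, from 28 back to 31: cycloperoxymercuration of 28 with Hg(OAc)2 in CH2Cl2 closes the dioxane reversibly, so the all-equatorial chair is reached under thermodynamic control, and gives (acetyloxy){[(3R,4R,6R)-6-[(2R,4E)-2-{[tert-butyl(dimethyl)silyl]oxy}-6-phenylhex-4-enyl]-4,6-dimethyl-1,2-dioxan-3-yl]methyl}mercury F1. Anion exchange of F1 with aqueous KBr gives bromo{[(3R,4R,6R)-6-[(2R,4E)-2-{[tert-butyl(dimethyl)silyl]oxy}-6-phenylhex-4-enyl]-4,6-dimethyl-1,2-dioxan-3-yl]methyl}mercury F2. Transmetalation of F2 to palladium with Li2PdCl4 under CO in methanol at low temperature, the known alkoxycarbonylation of β-oxygenated alkylmercurials, then gives 31. Ring closure and C3 control are thus separated from the carbonylation, and no free hydroperoxide meets palladium.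

**Step 11.**
- What may go wrong: poor facial selectivity. The six-membered magnesium chelate of a β-alkoxy methyl ketone distinguishes the two carbonyl faces less firmly than a five-membered chelate, and the methyl and methylene flanks are similar in size. Enolisation with loss of the β-alkoxy group would lower the yield further.
- Fallback with reagent control in place of chelation, from 6 back to 23: treatment of 6 with Zn and LiCl in THF gives iodo[(2S)-2-methylbut-3-enyl]zinc F3. Coupling of F3 with ethyl (2Z)-3-iodobut-2-enoate under Pd(PPh3)4 gives ethyl (2Z,5R)-3,5-dimethylhepta-2,6-dienoate F4. Reduction of F4 with i-Bu2AlH gives (2Z,5R)-3,5-dimethylhepta-2,6-dien-1-ol F5. Sharpless asymmetric epoxidation of F5 with Ti(OiPr)4, D-(−)-diisopropyl tartrate and t-BuOOH sets the tertiary C–O bond in [(2R,3S)-3-methyl-3-[(2R)-2-methylbut-3-enyl]oxiran-2-yl]methanol F6. Dess–Martin oxidation of F6 gives (2S,3S)-3-methyl-3-[(2R)-2-methylbut-3-enyl]oxirane-2-carbaldehyde F7. Corey–Chaykovsky epoxidation of F7 with dimethylsulfonium methylide gives (2S,3R)-2-methyl-2-[(2R)-2-methylbut-3-enyl]-3-(oxiran-2-yl)oxirane F8, as both epimers at the new oxirane carbon. Grignard reagent 16 with catalytic CuI opens only the terminal epoxide of F8 and gives (3E)-1-[(2R,3S)-3-methyl-3-[(2R)-2-methylbut-3-enyl]oxiran-2-yl]-5-phenylpent-3-en-1-ol F9. NaAlH2(OCH2CH2OMe)2 delivers hydride to the oxirane carbon of F9 next to the carbinol and gives 23 together with its epimer at the secondary carbinol carbon, (3R,5S,7R,9E)-3,5-dimethyl-11-phenylundeca-1,9-diene-5,7-diol F10; the epimer F10 is removed by chromatography.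

**Step 8.**
- What may go wrong: proton transfer from the doubly activated C12 methylene to the alkenyl carbanion in 15 or 16. This quenches the nucleophile or isomerises it to a 1-phenylallyl species, eroding yield and alkene geometry.
- Fallback forming the C11–C12 bond instead, from 14 back to 18: opening of 14 with LiC≡CH·H2NCH2CH2NH2 in DMSO gives (2S)-1-(2-methyl-1,3-dithian-2-yl)pent-4-yn-2-ol F11. Etherification of F11 with NaH and 4-methoxybenzyl chloride gives 2-[(2S)-2-[(4-methoxyphenyl)methoxy]pent-4-ynyl]-2-methyl-1,3-dithiane F12. Hydrozirconation of F12 with Cp2Zr(H)Cl gives chlorobis(cyclopentadienyl)[(1E,4S)-4-[(4-methoxyphenyl)methoxy]-5-(2-methyl-1,3-dithian-2-yl)pent-1-enyl]zirconium F13. Pd(PPh3)4-catalysed coupling of F13 with benzyl bromide in the presence of ZnCl2 gives 18 without an alkenyl anion next to a benzylic methylene, and step 9 is no longer needed.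

**Step 19.**
- What may go wrong: unselective deprotonation. A C7 enolate expels the peroxide oxygen from C6, abstraction of C3–H opens the ring by Kornblum–DeLaMare cleavage, and the ester enolate opens it by E1cB. Geometric control at C8=C9 may also be lost in the extended enolate.
- Fallback without strong base, from 33 directly to 36, replacing steps 19 and 20: MeTi(OiPr)3 adds to ketones, spares esters and does not enolise. It converts 33 into methyl 2-[(3S,4R,6R)-6-[(E)-2-hydroxy-2-methyl-6-phenylhex-4-enyl]-4,6-dimethyl-1,2-dioxan-3-yl]acetate F14, as both carbinol epimers. Syn-elimination from F14 with the Burgess reagent in warm toluene should remove the more acidic allylic C9 hydrogen and give 36; isomeric alkenes would be separated on silica impregnated with AgNO3.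

## Further compounds

F1 | step 16 | (acetyloxy){[(3R,4R,6R)-6-[(2R,4E)-2-{[tert-butyl(dimethyl)silyl]oxy}-6-phenylhex-4-enyl]-4,6-dimethyl-1,2-dioxan-3-yl]methyl}mercury | CC(=O)O[Hg]C[C@@H]1OO[C@@](C)(C[C@H](O[Si](C)(C)C(C)(C)C)C/C=C/Cc2ccccc2)C[C@H]1C
F2 | step 16 | bromo{[(3R,4R,6R)-6-[(2R,4E)-2-{[tert-butyl(dimethyl)silyl]oxy}-6-phenylhex-4-enyl]-4,6-dimethyl-1,2-dioxan-3-yl]methyl}mercury | Br[Hg]C[C@@H]1OO[C@@](C)(C[C@H](O[Si](C)(C)C(C)(C)C)C/C=C/Cc2ccccc2)C[C@H]1C
F3 | step 11 | iodo[(2S)-2-methylbut-3-enyl]zinc | I[Zn]C[C@@H](C)C=C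
F4 | step 11 | ethyl (2Z,5R)-3,5-dimethylhepta-2,6-dienoate | CCOC(=O)/C=C(C)\C[C@@H](C)C=C
F5 | step 11 | (2Z,5R)-3,5-dimethylhepta-2,6-dien-1-ol | OC/C=C(C)\C[C@@H](C)C=C
F6 | step 11 | [(2R,3S)-3-methyl-3-[(2R)-2-methylbut-3-enyl]oxiran-2-yl]methanol | OC[C@H]1O[C@@]1(C)C[C@@H](C)C=C
F7 | step 11 | (2S,3S)-3-methyl-3-[(2R)-2-methylbut-3-enyl]oxirane-2-carbaldehyde | O=C[C@H]1O[C@@]1(C)C[C@@H](C)C=C
F8 | step 11 | (2S,3R)-2-methyl-2-[(2R)-2-methylbut-3-enyl]-3-(oxiran-2-yl)oxirane | O1CC1[C@H]1O[C@@]1(C)C[C@@H](C)C=C
F9 | step 11 | (3E)-1-[(2R,3S)-3-methyl-3-[(2R)-2-methylbut-3-enyl]oxiran-2-yl]-5-phenylpent-3-en-1-ol | OC(C/C=C/Cc1ccccc1)[C@H]1O[C@@]1(C)C[C@@H](C)C=C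
F10 | step 11 | (3R,5S,7R,9E)-3,5-dimethyl-11-phenylundeca-1,9-diene-5,7-diol | C=C[C@H](C)C[C@](C)(O)C[C@H](O)C/C=C/Cc1ccccc1
F11 | step 8 | (2S)-1-(2-methyl-1,3-dithian-2-yl)pent-4-yn-2-ol | CC1(C[C@@H](O)CC#C)SCCCS1
F12 | step 8 | 2-[(2S)-2-[(4-methoxyphenyl)methoxy]pent-4-ynyl]-2-methyl-1,3-dithiane | CC1(C[C@@H](OCc2ccc(OC)cc2)CC#C)SCCCS1
F13 | step 8 | chlorobis(cyclopentadienyl)[(1E,4S)-4-[(4-methoxyphenyl)methoxy]-5-(2-methyl-1,3-dithian-2-yl)pent-1-enyl]zirconium | CC1(C[C@@H](OCc2ccc(OC)cc2)C/C=C/[Zr](Cl)(C2C=CC=C2)C2C=CC=C2)SCCCS1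
F14 | step 19 | methyl 2-[(3S,4R,6R)-6-[(E)-2-hydroxy-2-methyl-6-phenylhex-4-enyl]-4,6-dimethyl-1,2-dioxan-3-yl]acetate | COC(=O)C[C@@H]1OO[C@@](C)(CC(C)(O)C/C=C/Cc2ccccc2)C[C@H]1C
A1 | alternative 1 | methyl 2-[(4R)-6-[(E)-3-bromo-2-methylprop-2-enyl]-6-hydroxy-3-methoxy-4-methyl-1,2-dioxan-3-yl]acetate | COC(=O)CC1(OC)OOC(O)(C/C(C)=C/Br)C[C@H]1C
A2 | alternative 1 | methyl 2-[(4R)-2-[(E)-3-bromo-2-methylprop-2-enyl]-4-methylcyclobut-1-en-1-yl]acetate | COC(=O)CC1=C(C/C(C)=C/Br)C[C@H]1C
A3 | alternative 2 | methyl 2-[(3S,4R,6R)-6-[(E)-4-{[tert-butyl(dimethyl)silyl]oxy}-2-methylbut-2-enyl]-4,6-dimethyl-1,2-dioxan-3-yl]acetate | COC(=O)C[C@@H]1OO[C@@](C)(C/C(C)=C/CO[Si](C)(C)C(C)(C)C)C[C@H]1C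
A4 | alternative 2 | methyl (3S,4R,6R,8E)-3,6-bis(aminooxy)-10-{[tert-butyl(dimethyl)silyl]oxy}-4,6,8-trimethyldec-8-enoate | COC(=O)C[C@H](ON)[C@H](C)C[C@@](C)(ON)C/C(C)=C/CO[Si](C)(C)C(C)(C)C
A5 | alternative 3 | tert-butyl{2-[(3S,4R,6R)-6-[(E)-2-hydroxy-6-phenylhex-4-enyl]-4,6-dimethyl-1,2-dioxan-3-yl]ethoxy}diphenylsilane | CC(C)(C)[Si](c1ccccc1)(c1ccccc1)OCC[C@@H]2OO[C@@](C)(CC(O)C/C=C/Cc3ccccc3)C[C@H]2C
A6 | alternative 3 | tert-butyl{[(3S,4R)-3-hydroperoxy-4-methyl-5-[(2S)-2-methyl-4-[(E)-4-phenylbut-2-enyl]oxetan-2-yl]pentyl]oxy}diphenylsilane | CC(C)(C)[Si](c1ccccc1)(c1ccccc1)OCC[C@H](OO)[C@H](C)C[C@@]1(C)CC(C/C=C/Cc2ccccc2)O1
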